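**Retrosynthetic overview**
1. Feature: in ring B (C1–C10–C9–C8–C7–C6–C5) a single bare CH2, C7, separates oxygenated C6 (next to fusion carbon C5) from the methyl carbinol C8 (next to carbinol C9). This is the pattern of a cyclohepta-1,4-diene C5=C6–C7–C8=C9. It therefore maps onto a cyclopropane C6–C7–C8 that carries a cyclopentenyl group (C5=C1, ring A) on C6 and a vinyl group (C9=C10) on C8, cis to each other.
2. Late stage: phenol debenzylation; 8β,9α-diol by acid hydrolysis (attack at C8) of the 8α,9α-epoxide; 6α-ester by acylation of the equatorial alcohol from SmI2 reduction of the C6 ketone; isopropyl added from the α face to a C4 ketone.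
3. C5–H (α) and C6–O come from diene 14 by hydroxyl-directed β-epoxidation of C5=C6, then a 1,2-hydride shift from C4 to C5.
4. Ring B and quaternary C1 come from the Cope rearrangement of cis-divinylcyclopropane 13 (forms C1–C10, breaks C6–C8), with chirality passed from C6/C8 to C1.
5. 13 comes from bromoenone 1 (ring A, CBS reduction), Z-iodide 6 (Negishi coupling), CH2I2 (Charette cyclopropanation, C7) and Ph3P=CH2 (C10). Ring order: A (bought), cyclopropane, B.

Key step: step 8

Remark: daucane numbering is used throughout (C11–C13 isopropyl, C14 methyl on C8, C15 methyl on C1); β is the face of the C15 methyl and of the C4 oxygen, α the opposite face; 1, 4, 19 and 24 are taken as commercial; C4 passes through the key step as a secondary silyl ether and C6 without oxygen, because a C6 enol ether would later need protonation at C5 from the hindered α face, or base equilibration next to a β,γ-alkene and a β-hydroxyl group.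

**Step 1**
Reactants: 1 2-bromo-3-methylcyclopent-2-en-1-one
Product: 2 (1S)-2-bromo-3-methylcyclopent-2-en-1-ol
Conditions: (R)-2-methyl-CBS-oxazaborolidine (10 mol %), BH3·SMe2, THF, −20 °C
Reagents that add atoms: none
Why: Corey–Bakshi–Shibata reduction, in which the bromoalkenyl carbon acts as the large and the ring CH2 as the small ketone substituent, so the (R)-catalyst–borane complex should give the (S)-carbinol (the later 4β oxygen) by clean 1,2-reduction.

**Step 2**
Reactants: 2 (1S)-2-bromo-3-methylcyclopent-2-en-1-ol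
Product: 3 {[(1S)-2-bromo-3-methylcyclopent-2-en-1-yl]oxy}(tert-butyl)dimethylsilane
Conditions: TBSCl, imidazole, DMF, rt
Reagents that add atoms: tert-butyldimethylsilyl chloride, CC(C)(C)[Si](C)(C)Cl
Why: Imidazole-promoted silylation masks the hydroxyl so that it neither quenches the organometallics nor directs the zinc carbenoid of step 5 to C1=C5; no stereocentre is touched.

**Step 3**
Reactants: 4 prop-2-yn-1-ol
Product: 6 (Z)-3-iodo-2-methylprop-2-en-1-ol, via alkenylmagnesium alkoxide 5 (not isolated)
Conditions: MeMgBr (2.5 equiv), CuI (10 mol %), THF, −10 °C → rt; I2, −78 → 0 °C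
Reagents that add atoms: methylmagnesium bromide, C[Mg]Br; iodine, [I][I]
Why: Copper-catalysed carbomagnesiation of the propargylic alkoxide puts methyl on the internal carbon (C8) and magnesium on the terminal carbon (C6) cis to CH2O in a five-membered chelate, so iodinolysis with retention should give only the Z-iodide.

**Step 4**
Reactants: 3 {[(1S)-2-bromo-3-methylcyclopent-2-en-1-yl]oxy}(tert-butyl)dimethylsilane; 6 (Z)-3-iodo-2-methylprop-2-en-1-ol
Product: 10 (2Z)-3-[(5S)-5-(tert-butyldimethylsilyloxy)-2-methylcyclopent-1-en-1-yl]-2-methylprop-2-en-1-ol, via vinyllithium 7 (not isolated), via vinylzinc bromide 8 (not isolated), via sodium alkoxide 9 (not isolated)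
Conditions: 3, t-BuLi (2.1 equiv), THF, −78 °C; ZnBr2, −78 → 0 °C; 9 (from 6, NaH, THF, 0 °C), Pd(PPh3)4 (5 mol %), rt → 45 °C
Reagents that add atoms: none
Why: Bromine–lithium exchange, transmetallation to zinc and Negishi coupling under zerovalent palladium all proceed with retention at both sp2 carbons, so C5–C6 is formed with the cyclopentenyl group cis to CH2OH, the geometry that becomes the cis relation on the cyclopropane.

**Step 5**
Reactants: 10 (2Z)-3-[(5S)-5-(tert-butyldimethylsilyloxy)-2-methylcyclopent-1-en-1-yl]-2-methylprop-2-en-1-ol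
Product: 11 {(1S,2R)-2-[(5S)-5-(tert-butyldimethylsilyloxy)-2-methylcyclopent-1-en-1-yl]-1-methylcyclopropyl}methanol (cyclopentenyl and CH2OH cis)
Conditions: Et2Zn, CH2I2, DME, CH2Cl2, −10 °C; (4R,5R)-2-butyl-N,N,N′,N′-tetramethyl-1,3,2-dioxaborolane-4,5-dicarboxamide (1.2 equiv), −10 °C → rt
Reagents that add atoms: diiodomethane, C(I)I
Why: Charette asymmetric Simmons–Smith cyclopropanation, in which the zinc alkoxide–dioxaborolane complex delivers CH2 (C7) only to the allylic-alcohol alkene C6=C8 (C1=C5 is tetrasubstituted and has no free hydroxyl), syn-stereospecifically so that Z becomes cis, and the (4R,5R) ligand should select under reagent control the face that makes C8 S and C6 R.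

**Step 6**
Reactants: 11 {(1S,2R)-2-[(5S)-5-(tert-butyldimethylsilyloxy)-2-methylcyclopent-1-en-1-yl]-1-methylcyclopropyl}methanol
Product: 12 the corresponding cis-cyclopropanecarbaldehyde (C9 = CHO)
Conditions: Dess–Martin periodinane, CH2Cl2, 0 °C → rt
Reagents that add atoms: none
Why: Dess–Martin oxidation under neutral conditions; C8 is quaternary so the aldehyde cannot epimerise, and it is used at once because cis-2-alkenylcyclopropanecarbaldehydes can drift into a retro-Claisen equilibrium.

**Step 7**
Reactants: 12 cis-cyclopropanecarbaldehyde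
Product: 13 tert-butyl({(1S)-2-[(1R,2R)-2-ethenyl-2-methylcyclopropyl]-3-methylcyclopent-2-en-1-yl}oxy)dimethylsilane (cyclopentenyl on C6 and vinyl on C8 cis)
Conditions: Ph3PCH3Br, KN(SiMe3)2, THF, 0 °C; then 12, −78 → 0 °C
Reagents that add atoms: methyltriphenylphosphonium bromide, C[P+](c1ccccc1)(c1ccccc1)c1ccccc1.[Br-]
Why: Wittig methylenation of the non-enolisable aldehyde installs C10 at or below 0 °C, well under the temperature at which 13 should rearrange, so the precursor can be isolated and checked.

**Step 8**
Reactants: 13 cis-divinylcyclopropane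
Product: 14 (3S,8aR)-3-(tert-butyldimethylsilyloxy)-6,8a-dimethyl-1,2,3,5,8,8a-hexahydroazulene (4β-silyloxy-11,12,13-trinordauca-5,8-diene; C15 methyl β)
Conditions: PhMe (0.02 M, degassed), BHT (cat.), base-washed sealed tube, 130 °C
Reagents that add atoms: none
Why: Heating brings 13 into the endo-boat conformer with both alkene termini under the three-membered ring, and a concerted suprafacial [3,3] shift (divinylcyclopropane–cycloheptadiene Cope rearrangement) forms C1–C10 while the strained C6–C8 bond breaks and the π bonds move to C5=C6 and C8=C9. The closest known cases are thermal rearrangements of cis-2-vinylcyclopropyl groups on methyl-substituted cyclopentenyl and cyclopentenone rings, which also build a methyl-bearing quaternary fusion carbon and typically need heating above 100 °C because the methyl on the reacting terminus points at the endo hydrogen of C7. Ring B closes in this one pericyclic event as a cis,cis-cyclohepta-1,4-diene, and only the boat is geometrically possible, so no second mode of closure competes. C1 is the only new stereocentre: with C6 R and C8 R the vinyl terminus can reach only the face of C1 anti to the C4 silyloxy group, so C10 enters α and the methyl ends β (chirality transfer from the cyclopropane). The step needs the cis isomer only and no homodienyl 1,5-hydrogen shift; the Z-alkene of 10 fixed the cis relation, and the C8 methyl is trans to the cyclopentenyl group so no C–H bond is placed for the retro-ene path. The temperature should stay below that of C6–C8 homolysis, so the cyclopropane stereocentres should not scramble before they are consumed.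

**Step 9**
Reactants: 14 4β-silyloxy-11,12,13-trinordauca-5,8-diene
Product: 15 (3S,8aR)-6,8a-dimethyl-1,2,3,5,8,8a-hexahydroazulen-3-ol (11,12,13-trinordauca-5,8-dien-4β-ol)
Conditions: Bu4NF, THF, rt
Reagents that add atoms: none
Why: Fluoride-mediated desilylation frees the C4 hydroxyl that is needed next as directing group and then as hydride donor; nothing else is fluoride-sensitive.

**Step 10**
Reactants: 15 11,12,13-trinordauca-5,8-dien-4β-ol
Product: 16 5β,6β-epoxy-11,12,13-trinordauc-8-en-4β-ol (oxirane, hydroxyl and C15 methyl all β)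
Conditions: VO(acac)2 (2 mol %), t-BuOOH (decane), CH2Cl2, 0 °C
Reagents that add atoms: tert-butyl hydroperoxide, CC(C)(C)OO
Why: Vanadium-catalysed hydroxyl-directed epoxidation reaches only the allylic alkene C5=C6 (C8=C9 has no hydroxyl within reach) and delivers oxygen syn to the 4β-hydroxyl, which is also the convex face, setting C5 and C6 as the β-epoxide.

**Step 11**
Reactants: 16 5β,6β-epoxy-11,12,13-trinordauc-8-en-4β-ol
Product: 18 6β-(triethylsilyloxy)-11,12,13-trinor-5αH-dauc-8-en-4-one (trans-fused), via epoxy triethylsilyl ether 17 (not isolated)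
Conditions: Et3SiOTf (2.5 equiv), i-Pr2NEt (3 equiv), 4 Å MS, CH2Cl2, −78 → −40 °C
Reagents that add atoms: triethylsilyl trifluoromethanesulfonate, CC[Si](CC)(CC)OS(=O)(=O)C(F)(F)F
Why: Semipinacol-type rearrangement of a 2,3-epoxy silyl ether (non-aldol aldol rearrangement): silylation gives 17, silyl triflate activates the oxirane, and the α-face C4–H bond, antiperiplanar to the breaking C5–O bond and pushed by the silyloxy group, migrates to tertiary C5 with inversion, so H5 ends α (trans fusion), C4 becomes the ketone and the oxygen stays on C6 (β) as its silyl ether, all without an enolate that would be protonated from the β face.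

**Step 12**
Reactants: 18 6β-(triethylsilyloxy)-11,12,13-trinor-5αH-dauc-8-en-4-one; 19 isopropylmagnesium chloride
Product: 20 6β-(triethylsilyloxy)-5αH-dauc-8-en-4β-ol (isopropyl α)
Conditions: CeCl3 (anhydrous), THF; 19, −78 °C; then 18, −78 → −20 °C
Reagents that add atoms: none
Why: 1,2-Addition of the weakly basic organocerium reagent suppresses enolisation and β-hydride reduction, and since the β face of the cyclopentanone is blocked by the adjacent C5–C6 bond with its silyloxy group and by the C15 methyl, isopropyl should enter from the α face and leave the hydroxyl β.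

**Step 13**
Reactants: 20 6β-(triethylsilyloxy)-5αH-dauc-8-en-4β-ol
Product: 21 5αH-dauc-8-ene-4β,6β-diol
Conditions: Bu4NF, THF, 0 °C → rt
Reagents that add atoms: none
Why: Fluoride cleavage of the secondary triethylsilyl ether; the diol has no base-sensitive function and no stereocentre is touched.

**Step 14**
Reactants: 21 5αH-dauc-8-ene-4β,6β-diol
Product: 22 4β-hydroxy-5αH-dauc-8-en-6-one
Conditions: Dess–Martin periodinane, NaHCO3, CH2Cl2, 0 °C
Reagents that add atoms: none
Why: Dess–Martin oxidation touches only the secondary alcohol, and the buffered non-basic medium should leave C5 (α-H), the β,γ-alkene and the β-hydroxy ketone (no retro-aldol, no dehydration) intact.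

**Step 15**
Reactants: 22 4β-hydroxy-5αH-dauc-8-en-6-one
Product: 23 5αH-dauc-8-ene-4β,6α-diol (jaeschkeanadiol)
Conditions: SmI2 (3 equiv), H2O, THF, 0 °C
Reagents that add atoms: none
Why: Hydroxyl-assisted single-electron (ketyl) reduction: hydride reagents would attack from the open α side and return the axial 6β-alcohol, whereas the samarium ketyl/carbanion should settle with its bulky O–Sm group equatorial (away from the syn-axial C15 methyl, held by O4) and take up the small proton axially, giving the equatorial 6α-alcohol.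

**Step 16**
Reactants: 23 5αH-dauc-8-ene-4β,6α-diol; 24 4-(benzyloxy)benzoyl chloride
Product: 25 6α-[4-(benzyloxy)benzoyloxy]-5αH-dauc-8-en-4β-ol
Conditions: Et3N, DMAP (cat.), CH2Cl2, rt
Reagents that add atoms: none
Why: DMAP-catalysed acylation takes only the secondary equatorial 6α-hydroxyl, the tertiary C4 hydroxyl is inert, and the configuration at C6 is retained.

**Step 17**
Reactants: 25 6α-[4-(benzyloxy)benzoyloxy]-5αH-dauc-8-en-4β-ol
Product: 26 8α,9α-epoxy-6α-[4-(benzyloxy)benzoyloxy]-5αH-daucan-4β-ol
Conditions: mCPBA, NaHCO3, CH2Cl2, 0 °C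
Reagents that add atoms: 3-chloroperoxybenzoic acid, OOC(=O)c1cccc(Cl)c1
Why: Prilezhaev epoxidation of the only alkene; in the chair of the trans-fused ring B the axial C15 methyl leans over the β face of C9, so the peracid should approach from the α face.

**Step 18**
Reactants: 26 8α,9α-epoxide
Product: 27 6α-[4-(benzyloxy)benzoyloxy]-5αH-daucane-4β,8β,9α-triol
Conditions: HClO4 (5 % aq., cat.), THF–H2O, 0 °C
Reagents that add atoms: water, O
Why: Acid-catalysed epoxide hydrolysis of borderline SN2 character: water attacks the protonated oxirane at tertiary C8 from the β face with inversion while C9–O is retained, giving the 8β,9α-trans-diol, and the α-oriented ester cannot take part from the rear side.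

**Step 19**
Reactants: 27 6α-[4-(benzyloxy)benzoyloxy]-5αH-daucane-4β,8β,9α-triol
Product: 28 CNP0197754.1, 6α-(4-hydroxybenzoyloxy)-5αH-daucane-4β,8β,9α-triol
Conditions: H2 (1 atm), Pd/C, EtOAc, rt
Reagents that add atoms: none
Why: Hydrogenolysis of the benzyl aryl ether; no alkene is left, and the alkyl benzoate and the alcohols are inert.

**Compound list**
1 | 2-bromo-3-methylcyclopent-2-en-1-one | CC1=C(Br)C(=O)CC1 | starting material
2 | (1S)-2-bromo-3-methylcyclopent-2-en-1-ol | O[C@H]1CCC(C)=C1Br | intermediate
3 | {[(1S)-2-bromo-3-methylcyclopent-2-en-1-yl]oxy}(tert-butyl)dimethylsilane | CC(C)(C)[Si](C)(C)O[C@H]1CCC(C)=C1Br | intermediate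
4 | prop-2-yn-1-ol | C#CCO | starting material
5 | chelated (Z)-alkenylmagnesium alkoxide (Mg on C6 cis to CH2O) | Br[Mg]/C=C(/C)CO[Mg]Br | intermediate
6 | (Z)-3-iodo-2-methylprop-2-en-1-ol | I/C=C(/C)CO | intermediate
7 | [(5S)-5-(tert-butyldimethylsilyloxy)-2-methylcyclopent-1-en-1-yl]lithium | CC(C)(C)[Si](C)(C)O[C@H]1CCC(C)=C1[Li] | intermediate
8 | bromo[(5S)-5-(tert-butyldimethylsilyloxy)-2-methylcyclopent-1-en-1-yl]zinc | CC(C)(C)[Si](C)(C)O[C@H]1CCC(C)=C1[Zn]Br | intermediate
9 | sodium (Z)-3-iodo-2-methylprop-2-en-1-olate | I/C=C(/C)C[O-].[Na+] | intermediate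
10 | (2Z)-3-[(5S)-5-(tert-butyldimethylsilyloxy)-2-methylcyclopent-1-en-1-yl]-2-methylprop-2-en-1-ol | CC(C)(C)[Si](C)(C)O[C@H]1CCC(C)=C1/C=C(/C)CO | intermediate
11 | {(1S,2R)-2-[(5S)-5-(tert-butyldimethylsilyloxy)-2-methylcyclopent-1-en-1-yl]-1-methylcyclopropyl}methanol | CC(C)(C)[Si](C)(C)O[C@H]1CCC(C)=C1[C@@H]2C[C@]2(C)CO | intermediate
12 | cis-2-[(5S)-5-(tert-butyldimethylsilyloxy)-2-methylcyclopent-1-en-1-yl]-1-methylcyclopropanecarbaldehyde (configuration of 11) | CC(C)(C)[Si](C)(C)O[C@H]1CCC(C)=C1[C@@H]2C[C@]2(C)C=O | intermediate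
13 | tert-butyl({(1S)-2-[(1R,2R)-2-ethenyl-2-methylcyclopropyl]-3-methylcyclopent-2-en-1-yl}oxy)dimethylsilane | CC(C)(C)[Si](C)(C)O[C@H]1CCC(C)=C1[C@@H]2C[C@]2(C)C=C | intermediate
14 | (3S,8aR)-3-(tert-butyldimethylsilyloxy)-6,8a-dimethyl-1,2,3,5,8,8a-hexahydroazulene | CC(C)(C)[Si](C)(C)O[C@H]1CC[C@]2(C)CC=C(C)CC=C12 | intermediate
15 | (3S,8aR)-6,8a-dimethyl-1,2,3,5,8,8a-hexahydroazulen-3-ol | O[C@H]1CC[C@]2(C)CC=C(C)CC=C12 | intermediate
16 | 5β,6β-epoxy-11,12,13-trinordauc-8-en-4β-ol | O[C@H]1CC[C@]2(C)CC=C(C)C[C@H]3O[C@@]123 | intermediate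
17 | 5β,6β-epoxy-4β-(triethylsilyloxy)-11,12,13-trinordauc-8-ene | CC[Si](CC)(CC)O[C@H]1CC[C@]2(C)CC=C(C)C[C@H]3O[C@@]123 | intermediate
18 | 6β-(triethylsilyloxy)-11,12,13-trinor-5αH-dauc-8-en-4-one | O=C1CC[C@]2(C)CC=C(C)C[C@@H](O[Si](CC)(CC)CC)[C@@H]12 | intermediate
19 | isopropylmagnesium chloride | CC(C)[Mg]Cl | starting material
20 | 6β-(triethylsilyloxy)-5αH-dauc-8-en-4β-ol | CC(C)[C@]1(O)CC[C@]2(C)CC=C(C)C[C@@H](O[Si](CC)(CC)CC)[C@H]21 | intermediate
21 | 5αH-dauc-8-ene-4β,6β-diol | CC(C)[C@]1(O)CC[C@]2(C)CC=C(C)C[C@@H](O)[C@H]21 | intermediate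
22 | 4β-hydroxy-5αH-dauc-8-en-6-one | CC(C)[C@]1(O)CC[C@]2(C)CC=C(C)CC(=O)[C@H]21 | intermediate
23 | 5αH-dauc-8-ene-4β,6α-diol | CC(C)[C@]1(O)CC[C@]2(C)CC=C(C)C[C@H](O)[C@H]21 | intermediate
24 | 4-(benzyloxy)benzoyl chloride | O=C(Cl)c1ccc(OCc2ccccc2)cc1 | starting material
25 | 6α-[4-(benzyloxy)benzoyloxy]-5αH-dauc-8-en-4β-ol | CC(C)[C@]1(O)CC[C@]2(C)CC=C(C)C[C@H](OC(=O)c3ccc(OCc4ccccc4)cc3)[C@H]21 | intermediate
26 | 8α,9α-epoxy-6α-[4-(benzyloxy)benzoyloxy]-5αH-daucan-4β-ol | CC(C)[C@]1(O)CC[C@]2(C)C[C@@H]3O[C@]3(C)C[C@H](OC(=O)c4ccc(OCc5ccccc5)cc4)[C@H]21 | intermediate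
27 | 6α-[4-(benzyloxy)benzoyloxy]-5αH-daucane-4β,8β,9α-triol | CC(C)[C@]1(O)CC[C@]2(C)C[C@H](O)[C@@](C)(O)C[C@H](OC(=O)c3ccc(OCc4ccccc4)cc3)[C@H]21 | intermediate
28 | CNP0197754.1 | CC(C)[C@]1(O)CC[C@]2(C)C[C@H](O)[C@@](C)(O)C[C@H](OC(=O)c3ccc(O)cc3)[C@H]21 | target

**Step count**
Total step count: 19. Longest linear sequence: 18 (steps 1, 2 and 4–19, from 1).

**Steps most likely to fail**

Step 8. The methyl group on C1 has to pass the endo hydrogen of C7, and the neighbouring silyloxy-bearing C4 crowds the reactive rotamer. The rearrangement may therefore become so slow that the temperature has to approach the range of C6–C8 homolysis, where cis–trans stereomutation would erode the chirality transfer. The fallback sets out from 13 and changes the substrate.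
- Bu4NF gives the free cyclopentenol F1.
- Dess–Martin periodinane gives the cyclopentenone F2. Here C4 is flat and C1 is the electron-poor β-carbon of an enone, the substrate type for which this rearrangement is best documented.
- Thermolysis of F2 should give the bicyclic dienone F3.
- Reagent-controlled CBS reduction ((R)-2-methyl-CBS-oxazaborolidine, BH3·SMe2) of the C4 ketone brings the material back to the route at 15.

Step 11. The cationic character at C5 may be diverted into a Wagner–Meerwein shift of C10 (also close to antiperiplanar to the breaking C5–O bond), into opening of the oxirane by triflate, or into further silyl enol ether formation with loss of the C5 configuration. The fallback sets out from 16 and replaces the rearrangement by a radical opening.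
- Cp2TiCl (from Cp2TiCl2 and Mn) with 1,4-cyclohexadiene cleaves C5–O to the tertiary C5 radical. Its β face is covered by two titanium alkoxides and the C15 methyl, while the α face carries only H4, so hydrogen should arrive from α to give the trinor-4β,6β-diol F4.
- The sterically sensitive oxidant TEMPO/PhI(OAc)2 should take the open cyclopentanol and spare the axial 6β-hydroxyl, which is syn-axial to the methyl. This gives the 6β-hydroxy-4-ketone F5.
- Et3SiOTf/2,6-lutidine returns to the route at 18.

Step 15. Protonation of the samarium ketyl/carbanion may show poor facial selectivity and return the 6β-alcohol. Pinacol coupling, or retro-aldol cleavage of 22 by the samarium alkoxides, may also intervene. The fallback sets out from 21 and avoids ketone 22 altogether.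
- Mitsunobu inversion of the axial 6β-alcohol with the acidic 4-nitrobenzoic acid (PPh3, DIAD, PhMe) gives the 6α-(4-nitrobenzoate) F6. The tertiary hydroxyl stays untouched, and elimination toward C5 or C7 is the process to watch.
- Methanolysis (K2CO3, MeOH) returns to the route at 23.

**Further compounds**
F1 | step 8 | (1S)-2-[(1R,2R)-2-ethenyl-2-methylcyclopropyl]-3-methylcyclopent-2-en-1-ol | O[C@H]1CCC(C)=C1[C@@H]2C[C@]2(C)C=C
F2 | step 8 | 2-[(1R,2R)-2-ethenyl-2-methylcyclopropyl]-3-methylcyclopent-2-en-1-one | O=C1CCC(C)=C1[C@@H]2C[C@]2(C)C=C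
F3 | step 8 | (8aR)-6,8a-dimethyl-1,5,8,8a-tetrahydroazulen-3(2H)-one | O=C1CC[C@]2(C)CC=C(C)CC=C12
F4 | step 11 | 11,12,13-trinor-5αH-dauc-8-ene-4β,6β-diol | O[C@H]1CC[C@]2(C)CC=C(C)C[C@@H](O)[C@@H]12
F5 | step 11 | 6β-hydroxy-11,12,13-trinor-5αH-dauc-8-en-4-one | O=C1CC[C@]2(C)CC=C(C)C[C@@H](O)[C@@H]12
F6 | step 15 | 6α-(4-nitrobenzoyloxy)-5αH-dauc-8-en-4β-ol | CC(C)[C@]1(O)CC[C@]2(C)CC=C(C)C[C@H](OC(=O)c3ccc(cc3)[N+](=O)[O-])[C@H]21
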